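Something has to be left over here: the two substrates together are twice the reagent, so reagent is the limiting reagent, and I ask which route gets it.

starting material 0.31 M; second substrate 0.310 M; reagent 0.310 M; free catalyst 1.5 mM; added ligand 3.6 mM

    free catalyst + added ligand ⇌ idle complex B, settled at all times (K1 = 4200 /M)
    starting material + free catalyst ⇌ catalyst intermediate A (K2 = 2.7 /M, k2 = 59 /M/s)
    second substrate + catalyst intermediate A ⇌ idle complex A, settled at all times (K3 = 33 /M)
    second substrate + free catalyst ⇌ catalyst intermediate B (K4 = 1.9 /M, k4 = 50 /M/s)
    reagent + catalyst intermediate B → free catalyst + second product (k5 = 2.9 /M/s)
    reagent + catalyst intermediate A → free catalyst + target (k6 = 13 /M/s)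

- the form that holds most of the catalyst when 20 % of the starting material are converted (free catalyst / idle complex B / idle complex A / catalyst intermediate B / catalyst intermediate A)
- its share of the catalyst then
- apparent order in reagent when 20 % of the starting material are converted (percent change of the rate of making target for one percent more reagent charged)

The two routes look nearly the same: equal substrate charges, and binding at 59 /M/s against 50 /M/s. So I count lifetimes. A bound intermediate either falls back to free catalyst or meets reagent. Each falls back faster than it meets reagent.

Catalyst intermediate A: falls back at 21.9 /s, meets reagent at 4.03 /s.

Catalyst intermediate B: falls back at 26.3 /s, meets reagent at 0.899 /s.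

I call the reagent rate over the sum of both rates the escape chance: 15.6 % for catalyst intermediate A, 3.30 % for catalyst intermediate B.

Binding rate times escape chance gives the target route an edge at the charge of 5.56, though binding alone differs by 1.18. With that edge, I reckon the reagent left at the asked conversion as 0.237 M.

Per free catalyst, with half the catalyst guessed to sit on the ligand, I get these weights:

Idle complex B: 12.0

Catalyst intermediate A: 0.587

Idle complex A: 6.00

Catalyst intermediate B: 0.574

So I commit to idle complex B at 59.4 %. With the escape chance then at 12.4 %, and a charge that counts more in what is left, the order is 1.15.

The forecast says idle complex B, 59 % and order 1.21, on this ground: “The added ligand is in excess over the catalyst and binds it tightly”. My order is lower than the forecast's.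

The flask gives idle complex B at 59.1 % and order 1.2, with the conversion reached at 6.07 min.

At 1.00 min the flask reads 5.45 target per second product, with starting material at 96.0 % and reagent, which pays for both products, at 95.5 %. By 100 min the reagent is down to 4.00 %, which puts the escape chance of catalyst intermediate A at 0.733 %. Starting material then stands at 24.7 %, target at 75.2 %, second product at 0.0644 M, and idle complex B holds 75.6 % of the catalyst.

Its constants stand for no real mixture; the flask was simulated.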